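Assumption: the SMILES is read as (2S,3R,4R) (lignan numbering 7S,8R,8'R), i.e. aryl/CH2OH trans and CH2OH/benzyl cis on the tetrahydrofuran; this is natural (+)-lariciresinol.

## Retrosynthetic overview

1. The C7–O bond is made last: one of the two homotopic ArCH2 groups of C2-symmetric (R,R)-secoisolariciresinol is oxidised to a p-quinone methide (transient dearomatisation) and trapped 5-exo by the 1,4-diol.
2. (R,R)-Secoisolariciresinol comes from global LiAlH4 reduction of a C2-symmetric bis(N-acyloxazolidinone), which also removes the aryl pivalates.
3. The C8–C8' bond and both carbon stereocentres come from an auxiliary-controlled oxidative enolate homocoupling of a single monomer.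
4. The monomer is made from ferulic acid (hydrogenation, O-pivaloylation) and (S)-4-isopropyloxazolidin-2-one.
5. Ring order: only one ring is formed, the tetrahydrofuran, in the final step.

## Route

**Step 1**
Reactants: 1, ferulic acid
Product: 2, 3-(4-hydroxy-3-methoxyphenyl)propanoic acid (dihydroferulic acid)
Conditions: H2 (1 atm), 10% Pd/C, MeOH, rt
Reagents that add atoms: none (H2 only)
Why: Heterogeneous catalytic hydrogenation reduces the conjugated C=C and leaves the arene, phenol and acid untouched; no stereocentre is formed.

**Step 2**
Reactants: 2, dihydroferulic acid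
Product: 3, 3-[3-methoxy-4-(pivaloyloxy)phenyl]propanoic acid
Conditions: PivCl (2.3 equiv), pyridine, CH2Cl2, 0 °C → rt; then H2O/THF, rt; 1 M HCl work-up
Reagents that add atoms: pivaloyl chloride, CC(C)(C)C(=O)Cl
Why: Phenol O-acylation; the mixed carboxylic–pivalic anhydride formed at the acid is hydrolysed in the aqueous stir while the hindered aryl pivalate survives. The pivalate is chosen because it has no α-H (LDA-stable) and is removed for free in step 5.

**Step 3**
Reactants: 3, the O-pivaloyl acid; 4, (S)-4-isopropyloxazolidin-2-one
Product: 5, (S)-4-isopropyl-3-{3-[3-methoxy-4-(pivaloyloxy)phenyl]propanoyl}oxazolidin-2-one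
Conditions: PivCl (1.05 equiv), Et3N, THF, −20 °C; then LiCl, 4, rt
Reagents that add atoms: none (auxiliary 4 is a numbered reactant; PivCl only activates the acid)
Why: Mixed-anhydride N-acylation of an Evans oxazolidinone under mild LiCl/Et3N conditions; the aryl pivalate is inert and no new stereocentre is formed.

**Step 4**
Reactants: 5 (2 equiv)
Product: 6, (4S,4'S)-3,3'-{(2R,3R)-2,3-bis[3-methoxy-4-(pivaloyloxy)benzyl]butanedioyl}bis(4-isopropyloxazolidin-2-one)
Conditions: LDA (1.05 equiv), THF, −78 °C; then TiCl4 (1.1 equiv), −78 °C → rt; NH4Cl quench
Reagents that add atoms: none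
Why: Oxidative homocoupling of the chelated (Z)-imide enolate (Ti(IV)-mediated single-electron oxidation, α-radical/enolate dimerisation). Each α-carbon bonds on the face anti to the isopropyl group, the same facial sense as an Evans alkylation, so the (S)-auxiliary gives the C2-symmetric (R,R)-dimer; the minor R,S diastereomer is removed by chromatography or crystallisation.

**Step 5**
Reactants: 6
Product: 7, (−)-secoisolariciresinol, (2R,3R)-2,3-bis(4-hydroxy-3-methoxybenzyl)butane-1,4-diol
Conditions: LiAlH4 (excess), THF, 0 °C → rt; Rochelle salt / dilute HCl work-up
Reagents that add atoms: none (hydride only)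
Why: Reductive cleavage of both N-acyloxazolidinones to primary alcohols, with simultaneous reduction of both aryl pivalates to the free phenols. Any lactone formed by the first alkoxide attacking the neighbouring imide is also reduced to the same diol, and the α-stereocentres are not enolised, so (R,R) is retained.

**Step 6 (key step)**
Reactants: 7
Product: 8, (+)-lariciresinol, 4-[(2S,3R,4R)-4-(4-hydroxy-3-methoxybenzyl)-3-(hydroxymethyl)tetrahydrofuran-2-yl]-2-methoxyphenol
Conditions: DDQ (0.95 equiv, slow addition), anhydrous 1,4-dioxane (0.02 M), 15 °C → rt; aq. NaHCO3/ascorbate quench; recovered 7 recycled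
Reagents that add atoms: none
Why: DDQ dehydrogenation of a 4-alkylguaiacol gives a p-quinone methide, which is trapped by 5-exo oxa-1,6-addition of the C9'–OH with rearomatisation. The two ArCH2 groups are homotopic under the C2 axis, so attack at either gives the same product and the symmetry is broken only here. The 3,4-cis relationship follows directly from the (R,R) diol; the new C2 centre closes with the aryl group anti to the adjacent CH2OH (2,3-trans, 2S), which is also the thermodynamic isomer because the closure is reversible through the quinone methide.

## Compound list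

1 | ferulic acid | COc1cc(/C=C/C(=O)O)ccc1O | starting material
2 | dihydroferulic acid | COc1cc(CCC(=O)O)ccc1O | intermediate
3 | 3-[3-methoxy-4-(pivaloyloxy)phenyl]propanoic acid | COc1cc(CCC(=O)O)ccc1OC(=O)C(C)(C)C | intermediate
4 | (S)-4-isopropyloxazolidin-2-one | CC(C)[C@H]1COC(=O)N1 | starting material
5 | (S)-4-isopropyl-3-{3-[3-methoxy-4-(pivaloyloxy)phenyl]propanoyl}oxazolidin-2-one | CC(C)[C@H]1COC(=O)N1C(=O)CCc1ccc(OC(=O)C(C)(C)C)c(OC)c1 | intermediate
6 | (R,R)-bis-imide dimer | CC(C)[C@H]1COC(=O)N1C(=O)[C@H](Cc1ccc(OC(=O)C(C)(C)C)c(OC)c1)[C@@H](Cc1ccc(OC(=O)C(C)(C)C)c(OC)c1)C(=O)N1C(=O)OC[C@@H]1C(C)C | intermediate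
7 | (−)-secoisolariciresinol (2R,3R) | COc1cc(C[C@@H](CO)[C@@H](Cc2ccc(O)c(OC)c2)CO)ccc1O | intermediate
8 | (+)-lariciresinol (2S,3R,4R) | COc1cc(C[C@H]2CO[C@H](c3ccc(O)c(OC)c3)[C@H]2CO)ccc1O | target

## Summary

Total step count: 6. Longest linear sequence: 6 steps, from ferulic acid.

Three steps most likely to fail:

1. **Step 6 (mono-oxidation of 7).** The product still carries a second oxidisable ArCH2 (leading to pinoresinol) and a more hydridic C7–H (leading to ring-opened 7-oxo products). Friedel–Crafts closure to isolariciresinol is also possible if the medium turns acidic. Realistically this gives about 40–50% of 8 at partial conversion.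
   Fallback: oxidise through to C2-symmetric (+)-pinoresinol (≥2 equiv oxidant, both arms cyclise), then break the symmetry reductively by mono-hydrogenolysis of one benzylic C–O bond (H2, Pd/C, stopped after 1 equiv) to give 8.

2. **Step 4 (oxidative enolate homocoupling).** Yield and R,R : R,S ratio are moderate for this reaction class, and the aryl pivalate must survive the enolate and TiCl4.
   Fallback: build the (R,R)-dibenzylsuccinate skeleton stepwise. Stobbe condensation of O-protected vanillin with a succinate, Rh-catalysed asymmetric hydrogenation to the (R)-benzylsuccinate half-ester, reduction to (R)-β-benzyl-γ-butyrolactone, trans-selective α-benzylation, then LiAlH4 and deprotection give the same diol 7.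

3. **Step 5 (LiAlH4 on the hindered bis-imide).** Endocyclic attack on the oxazolidinone carbonyl would give ring-opened hydroxy-amides instead of the diol.
   Fallback: remove the auxiliaries hydrolytically (LiOH/H2O2, which also cleaves the pivalates) to the (R,R)-diacid, convert to the dimethyl ester (or cyclic anhydride), and reduce that with LiAlH4 to 7.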